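The data were computed from invented constants, and the scatter is random.

I have 4 questions on 3 new flasks, and the one asking for a figure is double product at the end of green.

| flask | starting material | partner | remark | time |
|---|---|---|---|---|
| summer | 1 M | 0.54 M | run made earlier |  |
| spring | 1 M | 1.2 M | run made earlier |  |
| winter | 1 M | 2.8 M | run made earlier |  |
| blue | 1.0 M | 0.500 M |  | 30 min |
| red | 1.0 M | 3.00 M |  | 30 min |
| green | 1.0 M | 0.800 M |  | 30 min |

| run | time / min | double product / % | mono adduct / % |
|---|---|---|---|
| summer | 6.00 | 1.8 | 22.9 |
| summer | 12.0 | 3.4 | 26.3 |
| summer | 20.0 | 3.7 | 27.1 |
| summer | 25.0 | 2.8 | 26.7 |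
| summer | 30.0 | 3.3 | 27.3 |
| spring | 6.00 | 6.2 | 34.2 |
| spring | 12.0 | 8.4 | 37.6 |
| spring | 20.0 | 6.1 | 37.4 |
| spring | 25.0 | 7.5 | 37.3 |
| spring | 30.0 | 8.8 | 37.3 |
| winter | 2.50 | 8.2 | 38.2 |
| winter | 5.00 | 11.0 | 41.9 |
| winter | 8.00 | 14.3 | 42.6 |
| winter | 15.0 | 15.1 | 44.0 |
| winter | 30.0 | 15.9 | 45.2 |

(each reading ± 0.5 percentage points)

- which of these holds the largest part of the starting material at the end of blue (mono adduct / double product / starting material)
- which of these holds the largest part of the starting material at the end of red (mono adduct / double product / starting material)
- which of these holds the largest part of the starting material at the end of green (mono adduct / double product / starting material)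
- double product at the end of green, in percent of the starting material charged

- the earlier runs were read with a standard deviation of 0.5 percentage points

1. Let M and D be mono adduct and double product as fractions of the starting material charged, and let U = M + 2D be the uptake, the partner bound per starting material charged. If two like sites fill by chance, each is taken with chance U/2, and D is the square of that chance. This chance case is my zero.

2. Read on winter at 30.0 min, the excess over chance, D divided by that square, is 1.07. Summer reads 1.15, but its D of 3.3% carries a scatter of 0.5 points.

3. Green's uptake is still unknown. Per partner charged, the bound share at 30.0 min falls as the charge rises: 62.8% in summer, 45.8% in spring and 27.5% in winter.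

4. The first extreme gives green the summer share, so D is 6.76%. The second gives it the spring share, so D is 3.59%. Green's charge of 0.800 M lies between those two runs, so I expect D between these figures.

5. A straight line between the two shares gives green 56.1%, an uptake of 44.9%, and my D of 5.40%.

6. The forecast names starting material for blue, mono adduct for red and starting material for green. It puts D at 5.2%, from 4.4% to 6.1%, and says of green: “This fits between summer and spring.” My figure stands 0.2 points higher.

The flask gives starting material for blue, mono adduct for red and starting material for green, with double product at 5.00% in green, inside the forecast's range.

starting material + partner → mono adduct (k = 0.280 /M/min); partner + mono adduct → double product (k = 0.160 /M/min); 2 partner → homo dimer (k = 0.350 /M/min) At 30.0 min, green holds 0.187 M of homo dimer, and partner, the limiting reagent, is down to 0.029% of its charge. Green's uptake is 42.7% against my 44.9%, while its excess over chance is 1.10 against 1.07 from winter. In the neighbour flask, green with 0.40 M of starting material, mono adduct at 42.1% and double product at 11.3% give an excess over chance of 1.08.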